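The question is what share of the G charged stands as E after the hour in blue, green, grey and teal, flasks with equal D and X and rising G.

| flask | G | D | X | remark | time |
|---|---|---|---|---|---|
| autumn | 12 mM | 20 mM | 0.56 mM | run made earlier |  |
| summer | 120 mM | 20 mM | 0.56 mM | run made earlier |  |
| blue | 20 mM | 20.0 mM | 0.56 mM |  | 1.0 h |
| green | 40 mM | 20.0 mM | 0.56 mM |  | 1.0 h |
| grey | 80 mM | 20.0 mM | 0.56 mM |  | 1.0 h |
| teal | 150 mM | 20.0 mM | 0.56 mM |  | 1.0 h |

| run | time / min | E / % | G / % |
|---|---|---|---|
| autumn | 5.00 | 23.2 | 43.2 |
| autumn | 15.0 | 43.5 | 7.4 |
| autumn | 25.0 | 47.8 | 1.4 |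
| autumn | 40.0 | 48.4 | 0 |
| summer | 3.00 | 2.7 | 82.3 |
| summer | 8.00 | 9.0 | 74.3 |
| summer | 20.0 | 23.1 | 60.1 |
| summer | 40.0 | 43.6 | 38.7 |

(standard deviation of a reading: 0.5 percentage points)

* amount of E at the end, in percent of the G charged for blue, green, grey, teal, in this order
* the shape of the row from first to last (rises, then falls / hardly changes / rises all the way / falls all the way / falls, then rises)

- "hardly changes" means that all values lie within two and a half points (for a concentration: within two and a half percent of the largest)

In summer the share of the charge that is neither G nor E reads 16.7% at 8.00 min and 17.7% at 40.0 min. That nearly constant share stands close to the D charge as a fraction of the G charge, 16.7%. So in summer G appears to leave one to one with D, and D appears to be the limiting reagent of this loss. For grey that fraction is 25.0%, and it is the toll: the most that D can take, leaving 75.0% of the grey charge as room for E. Teal has a toll of 13.3% and a room of 86.7%.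

In autumn the toll is 167%, above the whole charge, and E reads 48.4% at 40.0 min with G read at 0%. Blue, with a toll of 100%, should split nearly alike, at about that E or a little above. Green has a toll of 50.0%, so its E should stand a little above 50.0%.

Grey and teal also need pace. Frozen at the summer pace from 8.00 min to 20.0 min, E in the hour would reach 106% of the grey charge, more than its room, so grey should come close to 75.0%. For teal the late summer pace gives 49.2%, but that is the weak link: even after its toll, teal holds 1.80 times the G that summer held at 20.0 min. The earlier pace is the fairer one, and it gives 56.4%. The row should therefore rise to grey and then fall.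

The forecast stands at 49%, 55%, 66% and 56%, rises, then falls, holding “so G is consumed about 1:1 by D, with D running out”.

The flasks give 48.8%, 55.7%, 70.4% and 54.2%: rises, then falls.

    G + X → Z (k = 210 M⁻¹ min⁻¹)
    Z → J (k = 6.70 min⁻¹)
    J ⇌ X + E (K = 1.50 M, k = 4.90 min⁻¹)
    G + D → L (k = 5.30 M⁻¹ min⁻¹)

In blue the step G + D into L starts at 0.90 of the rate of the step G + X into Z, and L ends at 51.2% of the charge, under the blue toll, with 49% of D left. In grey and teal D stands at 0.015% and 0% of its charge at the hour, and L, at 25.0% and 13.3%, matches the tolls 25.0% and 13.3%; at 10.0 h, with G at 0%, teal holds E at 86.6%, against its room of 86.7%.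

The earlier runs and the new flask come from a simulation for an exercise; scatter was added.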